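## The problem

The target **30** is an all-cis 2,3,5,6-tetrasubstituted tetrahydropyran. The carbon chains at C6 and C10 are cis and equatorial, and the chlorine at C7 and the bromine at C9 are each cis to the neighbouring chain, so both halogens are axial on the same face. Such a 1,3-diaxial dihalide is best reached by SN2 inversion of equatorial hydroxyls, so the ring to build is an all-equatorial 2,6-dialkyl-tetrahydropyran-3,5-diol whose two hydroxyls must be told apart. C10 can serve as the conformational anchor that controls C6, but C7 and C9 have to be brought in rather than induced, and C8 between them is a bare methylene. The C10 chain ends in a trisubstituted (E)-bromoalkene (Br on C13, trans to C11), where both the position of bromine and the geometry must be fixed. The C6 chain is a (Z)-enyne that isomerises easily and carries an acidic alkyne hydrogen. The secondary halides eliminate under strong base and the vinyl bromide does not survive hydrogenation or low-valent metals, so halogens and enyne must arrive late and in the right order. The enabling feature is that the enyne begins at C5 on C6 while C7 next door bears a heteroatom: an allyl group on C6 and an acrylate on O7 close a seven-membered lactone (O7, C2, C3, C4, C5, C6, C7) that can only hold C3=C4 as a cis alkene and whose carbonyl carbon is C2.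

## Retrosynthesis

The C7–Cl bond is cut first: **30** comes from the (Z)-enyne alcohol **29** by substitution with inversion. Making the chloride last keeps the C7 oxygen available as the tether and spares the most elimination-prone centre from every basic or reducing step. The forward reaction must invert a hindered equatorial alcohol without touching the enyne.

In **29** the C1–C2 bond is cut. C1 is added to the aldehyde carbon C2 of the hydroxy enal **28**, the open form of lactol **26**, which is the reduction product of lactone **25**. Olefination of a C4 aldehyde with a propargyl reagent would set the geometry kinetically; this cut instead carries C3=C4 in as a finished Z-alkene. The forward steps need only avoid isomerising the Z-enal.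

Lactone **25** is opened at C3=C4 by ring-closing metathesis to the C6-allyl C7-acrylate **24**. Against a cross-metathesis or a Wittig reaction at the same bond, this cut makes the geometry a consequence of ring size. The precursor has one ring fewer, and both alkene carbons come from terminal vinyl groups supplied by allylmagnesium bromide **19** and acryloyl chloride **23**. The forward reaction must prefer seven-membered closure to dimerisation and ignore the bromoalkene.

Acrylate **24** is the ester of alcohol **22**, freed from benzyl ether **21**. In **21** the C5–C6 and C6–H bonds are cut together: **19** adds to lactone **18** and the hemiketal **20** is reduced. Allylation of a glycosyl cation would put carbon in axially and give the 2,6-trans isomer, whereas axial hydride gives the cis isomer. Lactone **18** has one stereocentre fewer, and the forward step needs only axial hydride delivery.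

Lactone **18** is the oxidation product of lactol **17**, obtained from methyl glycoside **16** by hydrolysis. In **16** the C9–Br bond is cut back, with inversion, to the equatorial alcohol **14**. Bromide goes in before the anomeric carbon is unmasked because a free 4-hydroxy-δ-lactone would rearrange to the γ-lactone. The methyl glycoside is the anomeric mask that is inert to Br2, Grignard reagents and acetylides alike.

In **14** the bromoalkene is cut in stages. C13–Br goes back to C13–Si in vinylsilane **11**, C13–C14 to iodoethane **9** and silylalkyne **8**, and C11–C12 to the primary triflate **6** and trimethylsilylacetylene **7**. A but-1-ynyl unit would deliver all four carbons at once, but hydrometalation of the resulting dialkylalkyne has nothing to distinguish C12 from C13. Silicon on C13 directs the metal there, and syn hydrometalation, retentive alkylation and invertive bromodesilylation fix the E geometry by mechanism. The forward steps require a substrate inert to Grignard reagents and Br2, which glycoside, benzyl ether and silyl ether are.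

Triflate **6** comes from diol **5**, the deprotected form of **4**. Compound **4** is the C3-deoxygenation product of xanthate **3**, made from benzyl ether **2** and the commercial acetal **1**. D-Glucose supplies C10 (its C5) and the equatorial oxygens at C7 and C9 (its O2 and O4), already differentiated by the 4,6-acetal. The only superfluous atom, O3, is removed by radical deoxygenation to give the C8 methylene.

## Roads not taken

Alternative 1: The cut runs through C7–C8 and C8–C9. Nitromethane (**A3**) supplies C8 and condenses twice, by Henry reactions under base, with the dialdehyde ether **A2** to close the ring as the 4-nitrotetrahydropyran-3,5-diol **A1**.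
- Merits: one step makes two C–C bonds, the ring and three stereocentres, and thermodynamic control should favour the all-equatorial isomer needed here. In ring-forming economy this is clearly better than the chosen plan.
- Weak points: C8 is a methylene in the target, so the nitro group must be removed from a secondary carbon flanked by two hydroxyls. Radical denitration of such centres is sluggish and β-elimination competes. The two hydroxyls of **A1** differ only through remote chains, yet one must become chloride and the other bromide. **A2** itself needs two defined ether stereocentres, and both the (E)-bromoalkene and the (Z)-enyne would still have to be made by olefination of its two arms.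
- Comparison: the chosen plan sets against it oxygens that are differentiated from the first compound and an O3 removed by a dependable deoxygenation.

Alternative 2: The cut runs through C6–C7 and C9–C10. Furan (**A5**) and the oxyallyl cation generated reductively from 1,1,3,3-tetrabromoacetone (**A6**) combine in a [4+3] cycloaddition to the meso oxabicycle **A4**.
- Merits: it is the shortest way to a cis-2,6-disubstituted tetrahydropyran. The oxygen bridge guarantees the C6/C10 relationship, and cleavage of the alkene would expose C5 and C11 together.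
- Weak points: **A4** is achiral, so a desymmetrisation decides the absolute configuration. It has no heteroatoms at C7 and C9 and a carbonyl on C8, where the target has the reverse pattern; two equatorial oxygenations and a carbonyl deletion are needed. The two arms released by alkene cleavage are identical and must be differentiated.
- Comparison: the chosen plan is longer, but every ring carbon arrives at its final oxidation level and no step has to create absolute configuration.

Alternative 3: The cut runs through O–C10 and C10–C11. The copper carbenoid from diazoketone **A8** is attacked by the C6 allyl ether oxygen, and the oxonium ylide rearranges by a [2,3] shift to the tetrahydropyranone **A7**.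
- Merits: one step builds the ring, the C10–C11 bond and the 2,6-cis relationship. The C9 ketone can be reduced to the equatorial alcohol needed for bromide inversion, and the C7 silyl ether is already distinct. In steps to the ring this road is probably shorter than the sugar route.
- Weak points: the allyl group arrives on C10 as a terminal alkene, which must be cleaved and rebuilt into the (E)-C12=C13(Br) unit; halo-olefination of an aldehyde tends to the wrong isomer. **A8** needs its C6 and C7 centres from asymmetric synthesis, and [1,2]-shift and C–H insertion compete with the rearrangement. The (Z)-enyne would come from olefination with imperfect selectivity, unless the lactone tactic of the chosen plan were grafted on.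
- Comparison: the chosen plan offers ring-enforced Z geometry, a silicon-defined bromoalkene and chiral-pool stereocentres. If the lactone tactic were borrowed, its advantage would shrink to the last two points.

Key step: step 16

Remark on the chemistry: lactols **17**, **20** and **26** are anomeric mixtures and dibromide **12** is a pair of anti-addition diastereomers; these centres are left open in the SMILES because both forms converge in the following operation. Compounds **1**, **7**, **9**, **19**, **23** and **27** are taken as commercially available.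

## Route

Step 1
Reactants: 1 methyl 4,6-O-[(R)-benzylidene]-α-D-glucopyranoside
Product: 2 methyl 2-O-benzyl-4,6-O-[(R)-benzylidene]-α-D-glucopyranoside
Conditions: BnBr, n-Bu4NHSO4 (cat.), 5% NaOH (aq), CH2Cl2, reflux
Reagents that add atoms: benzyl bromide, BrCc1ccccc1
Why: Williamson etherification under phase-transfer conditions; O2 is the more acidic hydroxyl (inductive effect of the anomeric centre), so the ion pair should form and react there preferentially, and the minor 3-O-benzyl and dibenzyl ethers are removed by chromatography.

Step 2
Reactants: 2 methyl 2-O-benzyl-4,6-O-[(R)-benzylidene]-α-D-glucopyranoside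
Product: 3 methyl 2-O-benzyl-4,6-O-[(R)-benzylidene]-3-O-[(methylsulfanyl)carbonothioyl]-α-D-glucopyranoside
Conditions: NaH, imidazole (cat.), THF, 0 °C; CS2; MeI, rt
Reagents that add atoms: carbon disulfide, S=C=S; iodomethane, CI
Why: Xanthate formation, the first half of a Barton–McCombie deoxygenation; the only free hydroxyl is deprotonated, adds to CS2 and is S-methylated, while acetal, benzyl ether and glycoside are inert to base.

Step 3
Reactants: 3 methyl 2-O-benzyl-4,6-O-[(R)-benzylidene]-3-O-[(methylsulfanyl)carbonothioyl]-α-D-glucopyranoside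
Product: 4 methyl 2-O-benzyl-4,6-O-[(R)-benzylidene]-3-deoxy-α-D-ribo-hexopyranoside
Conditions: Bu3SnH, AIBN (cat.), toluene, 110 °C
Reagents that add atoms: none
Why: Barton–McCombie radical deoxygenation; the stannyl radical adds to the thiocarbonyl, the secondary C3 radical fragments off and takes hydrogen from Bu3SnH, and since C3 becomes the C8 methylene no stereocentre is at stake.

Step 4
Reactants: 4 methyl 2-O-benzyl-4,6-O-[(R)-benzylidene]-3-deoxy-α-D-ribo-hexopyranoside
Product: 5 methyl 2-O-benzyl-3-deoxy-α-D-ribo-hexopyranoside
Conditions: TsOH·H2O (cat.), MeOH, rt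
Reagents that add atoms: none
Why: Acid-catalysed transacetalisation to methanol releases the 4,6-diol; in methanol the methyl glycoside can only exchange with itself and the benzyl ether is untouched.

Step 5
Reactants: 5 methyl 2-O-benzyl-3-deoxy-α-D-ribo-hexopyranoside
Product: 6 methyl 2-O-benzyl-3-deoxy-4-O-triethylsilyl-6-O-trifluoromethanesulfonyl-α-D-ribo-hexopyranoside
Conditions: Tf2O, 2,6-lutidine, CH2Cl2, −78 °C; then Et3SiOTf, −78 → −40 °C; used at once
Reagents that add atoms: trifluoromethanesulfonic anhydride, O=S(=O)(OS(=O)(=O)C(F)(F)F)C(F)(F)F; triethylsilyl trifluoromethanesulfonate, CC[Si](CC)(CC)OS(=O)(=O)C(F)(F)F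
Why: Chemoselective triflation of the primary hydroxyl at low temperature followed by silylation of the secondary one in the same flask (one-pot triflation–silylation of a 1,3-diol); the silyl ether keeps a C4 alkoxide from closing an oxetane in the next step.

Step 6
Reactants: 6 methyl 2-O-benzyl-3-deoxy-4-O-triethylsilyl-6-O-trifluoromethanesulfonyl-α-D-ribo-hexopyranoside; 7 trimethylsilylacetylene
Product: 8 methyl 2-O-benzyl-3,6-dideoxy-4-O-triethylsilyl-6-C-[(trimethylsilyl)ethynyl]-α-D-ribo-hexopyranoside
Conditions: 7, n-BuLi, THF, −78 °C; then 6, DMPU, −78 → −30 °C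
Reagents that add atoms: trimethylsilylacetylene, C#C[Si](C)(C)C
Why: SN2 alkylation of a lithium acetylide by a primary triflate with a dipolar cosolvent forms C11–C12; the silicon on the alkyne terminus later decides the regiochemistry at C13.

Step 7
Reactants: 8 methyl 2-O-benzyl-3,6-dideoxy-4-O-triethylsilyl-6-C-[(trimethylsilyl)ethynyl]-α-D-ribo-hexopyranoside; 9 iodoethane
Product: 11 methyl 2-O-benzyl-3,6-dideoxy-4-O-triethylsilyl-6-C-[(Z)-2-(trimethylsilyl)but-1-enyl]-α-D-ribo-hexopyranoside, via vinylmagnesium bromide 10 (not isolated)
Conditions: i-BuMgBr, Cp2TiCl2 (5 mol%), Et2O, 25 °C; then EtI, CuI (10 mol%), THF, 0 → 25 °C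
Reagents that add atoms: iodoethane, CCI
Why: Titanocene-catalysed hydromagnesiation of a 1-silylalkyne adds H and Mg syn with magnesium on the silicon-bearing carbon C13; copper-catalysed alkylation of the vinyl Grignard reagent with iodoethane proceeds with retention, so silicon ends cis and ethyl trans to C11.

Step 8
Reactants: 11 methyl 2-O-benzyl-3,6-dideoxy-4-O-triethylsilyl-6-C-[(Z)-2-(trimethylsilyl)but-1-enyl]-α-D-ribo-hexopyranoside
Product: 14 methyl 2-O-benzyl-6-C-[(E)-2-bromobut-1-enyl]-3,6-dideoxy-α-D-ribo-hexopyranoside, via anti-dibromide 12 (not isolated), via triethylsilyl ether 13 (not isolated)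
Conditions: Br2, CH2Cl2, −78 °C; NaOMe, MeOH, 0 °C → rt; then 1 M HCl (aq), THF, rt
Reagents that add atoms: bromine, BrBr
Why: Bromodesilylation of a vinylsilane with inversion: anti addition of Br2, then methoxide-induced anti elimination of bromide and the silyl group, turns the (Z)-vinylsilane into the (E)-bromoalkene (Br trans to C11, ethyl cis). Dilute acid then hydrolyses the triethylsilyl ether while glycoside and benzyl ether are stable.

Step 9
Reactants: 14 methyl 2-O-benzyl-6-C-[(E)-2-bromobut-1-enyl]-3,6-dideoxy-α-D-ribo-hexopyranoside
Product: 16 methyl 2-O-benzyl-4-bromo-6-C-[(E)-2-bromobut-1-enyl]-3,4,6-trideoxy-α-D-xylo-hexopyranoside, via 4-O-triflate 15 (not isolated)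
Conditions: Tf2O, 2,6-lutidine, CH2Cl2, −20 °C; then n-Bu4NBr, toluene, rt → 40 °C
Reagents that add atoms: tetrabutylammonium bromide, CCCC[N+](CCCC)(CCCC)CCCC.[Br-]
Why: Sulfonate displacement by bromide (SN2) at C4 of a pyranoside; the equatorial triflate has no antiperiplanar hydrogen, so substitution with inversion should outrun elimination and give the axial C9 bromide.

Step 10
Reactants: 16 methyl 2-O-benzyl-4-bromo-6-C-[(E)-2-bromobut-1-enyl]-3,4,6-trideoxy-α-D-xylo-hexopyranoside
Product: 17 2-O-benzyl-4-bromo-6-C-[(E)-2-bromobut-1-enyl]-3,4,6-trideoxy-D-xylo-hexopyranose (anomeric mixture)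
Conditions: 2 M HCl (aq)/1,4-dioxane (1:1), 80 °C
Reagents that add atoms: water, O
Why: Acid-catalysed hydrolysis of a methyl glycoside through the oxocarbenium ion, helped by the missing C3 oxygen; benzyl ether, secondary bromide and vinyl bromide should tolerate aqueous acid, and with no C4 hydroxyl only the pyranose can form.

Step 11
Reactants: 17 2-O-benzyl-4-bromo-6-C-[(E)-2-bromobut-1-enyl]-3,4,6-trideoxy-D-xylo-hexopyranose
Product: 18 2-O-benzyl-4-bromo-6-C-[(E)-2-bromobut-1-enyl]-3,4,6-trideoxy-D-xylo-hexono-1,5-lactone
Conditions: n-Pr4N[RuO4] (5 mol%), N-methylmorpholine N-oxide, 4 Å MS, CH2Cl2, rt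
Reagents that add atoms: none
Why: Ley–Griffith oxidation of a lactol to the 1,5-lactone under neutral conditions; with no leaving group on C3 the lactone cannot undergo β-elimination.

Step 12
Reactants: 18 2-O-benzyl-4-bromo-6-C-[(E)-2-bromobut-1-enyl]-3,4,6-trideoxy-D-xylo-hexono-1,5-lactone; 19 allylmagnesium bromide
Product: 20 hemiketal formed by addition of the allyl group to C1 of 18 (2-allyl-2-hydroxytetrahydropyran; C7 benzyloxy, C9 bromo, C10 (E)-3-bromopent-2-enyl; hemiketal centre open)
Conditions: CH2=CHCH2MgBr, THF, −78 °C
Reagents that add atoms: allylmagnesium bromide, C=CC[Mg]Br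
Why: Grignard addition to a δ-lactone at low temperature stops at the tetrahedral magnesium alkoxide and gives the hemiketal on work-up (first half of the lactone-to-C-glycoside sequence); the halides do not react at −78 °C.

Step 13
Reactants: 20 hemiketal from step 12
Product: 21 (2S,3R,5R,6R)-2-allyl-3-benzyloxy-5-bromo-6-[(E)-3-bromopent-2-enyl]tetrahydropyran (target numbering 6S,7R,9R,10R)
Conditions: Et3SiH, BF3·OEt2, MeCN/CH2Cl2, −40 → −10 °C
Reagents that add atoms: none
Why: Ionic reduction of a hemiketal: BF3·OEt2 generates the cyclic oxocarbenium ion and Et3SiH delivers hydride axially through a chair-like transition state, so the allyl group ends equatorial and cis to the C10 chain (C6 set as S). The equatorial C10 chain and the axial C9 bromide favour the same half-chair.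

Step 14
Reactants: 21 (2S,3R,5R,6R)-2-allyl-3-benzyloxy-5-bromo-6-[(E)-3-bromopent-2-enyl]tetrahydropyran
Product: 22 (2S,3R,5R,6R)-2-allyl-5-bromo-6-[(E)-3-bromopent-2-enyl]tetrahydropyran-3-ol
Conditions: BCl3, C6HMe5, CH2Cl2, −78 °C
Reagents that add atoms: none
Why: Lewis acid cleavage of a benzyl ether with BCl3 at low temperature, with pentamethylbenzene trapping the benzyl cation; alkene, alkyl bromide and vinyl bromide are tolerated where hydrogenolysis would not be.

Step 15
Reactants: 22 (2S,3R,5R,6R)-2-allyl-5-bromo-6-[(E)-3-bromopent-2-enyl]tetrahydropyran-3-ol; 23 acryloyl chloride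
Product: 24 (2S,3R,5R,6R)-2-allyl-5-bromo-6-[(E)-3-bromopent-2-enyl]tetrahydropyran-3-yl acrylate
Conditions: CH2=CHCOCl, i-Pr2NEt, CH2Cl2, −20 → 0 °C
Reagents that add atoms: acryloyl chloride, C=CC(=O)Cl
Why: Acylation of the equatorial C7 hydroxyl by an acid chloride with a hindered amine base; low temperature suppresses conjugate addition to the acrylate.

Step 16
Reactants: 24 (2S,3R,5R,6R)-2-allyl-5-bromo-6-[(E)-3-bromopent-2-enyl]tetrahydropyran-3-yl acrylate
Product: 25 trans-fused (Z)-unsaturated seven-membered lactone (ring O7–C2(=O)–C3=C4–C5–C6–C7 on the tetrahydropyran; C9 bromo, C10 (E)-3-bromopent-2-enyl; 6S,7R,9R,10R)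
Conditions: RuCl2(H2IMes)(PCy3)(=CHPh) (second-generation Grubbs catalyst, 10 mol%), CH2Cl2 (2 mM), 40 °C
Reagents that add atoms: none
Why: Ring-closing olefin metathesis, the known closure of acrylate esters of unsaturated alcohols to α,β-unsaturated lactones. The ruthenium benzylidene initiates at the monosubstituted, electron-neutral allyl alkene to give an alkylidene at C4; [2+2] cycloaddition with the acrylate C=C, cycloreversion and loss of ethene form C3=C4. The ring closed is the seven-membered lactone O7–C2–C3–C4–C5–C6–C7, by metathesis of two terminal alkenes whose tether arms are both equatorial on the chair tetrahydropyran (trans fusion), so the existing ring pays part of the entropy. No stereocentre is formed; the only stereochemical element is the alkene geometry, and a seven-membered ring can hold only the cis (Z) double bond. The step needs chemoselectivity against the trisubstituted bromoalkene, which is hindered, deactivated by bromine and a poor metathesis partner. It also needs closure to beat dimerisation, which millimolar concentration and the escape of ethene should secure. The axial C9 bromide is a spectator under these neutral conditions.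

Step 17
Reactants: 25 trans-fused (Z)-unsaturated seven-membered lactone
Product: 26 (Z)-unsaturated seven-membered lactol (C2 hemiacetal, anomeric mixture)
Conditions: i-Bu2AlH, CH2Cl2, −78 °C
Reagents that add atoms: none
Why: Partial reduction of a lactone with i-Bu2AlH at −78 °C; the tetrahedral aluminate collapses only on work-up, giving the lactol, and 1,2-addition is preferred to conjugate reduction.

Step 18
Reactants: 26 (Z)-unsaturated seven-membered lactol; 27 trimethylsilyldiazomethane
Product: 29 (2S,3R,5R,6R)-5-bromo-6-[(E)-3-bromopent-2-enyl]-2-[(Z)-pent-2-en-4-ynyl]tetrahydropyran-3-ol, via hydroxy enal 28 (not isolated)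
Conditions: Me3SiCHN2, LiN(i-Pr)2, THF, −78 °C; then 26, −78 → 0 °C
Reagents that add atoms: trimethylsilyldiazomethane, C[Si](C)(C)C=[N+]=[N-]
Why: Colvin homologation: the lactol equilibrates with the (Z)-hydroxy enal, the lithiated diazo compound adds to the aldehyde, and Peterson-type loss of silanolate and of N2 gives an alkylidene carbene whose 1,2-hydrogen shift forms the C1–C2 triple bond. C3=C4 is not involved, and low temperature disfavours oxa-Michael addition of the C7 alkoxide.

Step 19
Reactants: 29 (2S,3R,5R,6R)-5-bromo-6-[(E)-3-bromopent-2-enyl]-2-[(Z)-pent-2-en-4-ynyl]tetrahydropyran-3-ol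
Product: 30 (2S,3S,5R,6R)-5-bromo-6-[(E)-3-bromopent-2-enyl]-3-chloro-2-[(Z)-pent-2-en-4-ynyl]tetrahydropyran (target)
Conditions: CCl4, (n-C8H17)3P, toluene, 70 °C
Reagents that add atoms: tetrachloromethane, ClC(Cl)(Cl)Cl
Why: Appel chlorination: the alkoxyphosphonium ion at the equatorial C7 oxygen is displaced by chloride with inversion (SN2), giving the axial chloride cis to the C5 chain; an equatorial leaving group has no antiperiplanar hydrogen, which limits elimination.

## Compound list

1 | methyl 4,6-O-[(R)-benzylidene]-α-D-glucopyranoside | CO[C@H]1O[C@@H]2CO[C@@H](c3ccccc3)O[C@H]2[C@H](O)[C@H]1O | starting material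
2 | methyl 2-O-benzyl-4,6-O-[(R)-benzylidene]-α-D-glucopyranoside | CO[C@H]1O[C@@H]2CO[C@@H](c3ccccc3)O[C@H]2[C@H](O)[C@H]1OCc4ccccc4 | intermediate
3 | methyl 2-O-benzyl-4,6-O-[(R)-benzylidene]-3-O-[(methylsulfanyl)carbonothioyl]-α-D-glucopyranoside | CO[C@H]1O[C@@H]2CO[C@@H](c3ccccc3)O[C@H]2[C@H](OC(=S)SC)[C@H]1OCc4ccccc4 | intermediate
4 | methyl 2-O-benzyl-4,6-O-[(R)-benzylidene]-3-deoxy-α-D-ribo-hexopyranoside | CO[C@H]1O[C@@H]2CO[C@@H](c3ccccc3)O[C@H]2C[C@H]1OCc4ccccc4 | intermediate
5 | methyl 2-O-benzyl-3-deoxy-α-D-ribo-hexopyranoside | CO[C@H]1O[C@H](CO)[C@@H](O)C[C@H]1OCc2ccccc2 | intermediate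
6 | methyl 2-O-benzyl-3-deoxy-4-O-triethylsilyl-6-O-trifluoromethanesulfonyl-α-D-ribo-hexopyranoside | CO[C@H]1O[C@H](COS(=O)(=O)C(F)(F)F)[C@@H](O[Si](CC)(CC)CC)C[C@H]1OCc2ccccc2 | intermediate
7 | trimethylsilylacetylene | C#C[Si](C)(C)C | starting material
8 | methyl 2-O-benzyl-3,6-dideoxy-4-O-triethylsilyl-6-C-[(trimethylsilyl)ethynyl]-α-D-ribo-hexopyranoside | CO[C@H]1O[C@H](CC#C[Si](C)(C)C)[C@@H](O[Si](CC)(CC)CC)C[C@H]1OCc2ccccc2 | intermediate
9 | iodoethane | CCI | starting material
10 | vinylmagnesium bromide from syn hydromagnesiation of 8 (Mg and SiMe3 on C13, Mg trans to C11) | CO[C@H]1O[C@H](C/C=C(/[Mg]Br)[Si](C)(C)C)[C@@H](O[Si](CC)(CC)CC)C[C@H]1OCc2ccccc2 | intermediate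
11 | methyl 2-O-benzyl-3,6-dideoxy-4-O-triethylsilyl-6-C-[(Z)-2-(trimethylsilyl)but-1-enyl]-α-D-ribo-hexopyranoside | CO[C@H]1O[C@H](C/C=C(/CC)[Si](C)(C)C)[C@@H](O[Si](CC)(CC)CC)C[C@H]1OCc2ccccc2 | intermediate
12 | anti-dibromide of 11 (6-C-[1,2-dibromo-2-(trimethylsilyl)butyl], two anti diastereomers) | CO[C@H]1O[C@H](CC(Br)C(Br)(CC)[Si](C)(C)C)[C@@H](O[Si](CC)(CC)CC)C[C@H]1OCc2ccccc2 | intermediate
13 | methyl 2-O-benzyl-6-C-[(E)-2-bromobut-1-enyl]-3,6-dideoxy-4-O-triethylsilyl-α-D-ribo-hexopyranoside | CO[C@H]1O[C@H](C/C=C(/Br)CC)[C@@H](O[Si](CC)(CC)CC)C[C@H]1OCc2ccccc2 | intermediate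
14 | methyl 2-O-benzyl-6-C-[(E)-2-bromobut-1-enyl]-3,6-dideoxy-α-D-ribo-hexopyranoside | CO[C@H]1O[C@H](C/C=C(/Br)CC)[C@@H](O)C[C@H]1OCc2ccccc2 | intermediate
15 | 4-O-trifluoromethanesulfonate of 14 | CO[C@H]1O[C@H](C/C=C(/Br)CC)[C@@H](OS(=O)(=O)C(F)(F)F)C[C@H]1OCc2ccccc2 | intermediate
16 | methyl 2-O-benzyl-4-bromo-6-C-[(E)-2-bromobut-1-enyl]-3,4,6-trideoxy-α-D-xylo-hexopyranoside | CO[C@H]1O[C@H](C/C=C(/Br)CC)[C@H](Br)C[C@H]1OCc2ccccc2 | intermediate
17 | 2-O-benzyl-4-bromo-6-C-[(E)-2-bromobut-1-enyl]-3,4,6-trideoxy-D-xylo-hexopyranose (anomeric mixture) | OC1O[C@H](C/C=C(/Br)CC)[C@H](Br)C[C@H]1OCc2ccccc2 | intermediate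
18 | 2-O-benzyl-4-bromo-6-C-[(E)-2-bromobut-1-enyl]-3,4,6-trideoxy-D-xylo-hexono-1,5-lactone | O=C1O[C@H](C/C=C(/Br)CC)[C@H](Br)C[C@H]1OCc2ccccc2 | intermediate
19 | allylmagnesium bromide | C=CC[Mg]Br | starting material
20 | 2-allyl-2-hydroxytetrahydropyran hemiketal from 18 (C7 benzyloxy, C9 bromo, C10 (E)-3-bromopent-2-enyl; hemiketal centre open) | C=CCC1(O)O[C@H](C/C=C(/Br)CC)[C@H](Br)C[C@H]1OCc2ccccc2 | intermediate
21 | (2S,3R,5R,6R)-2-allyl-3-benzyloxy-5-bromo-6-[(E)-3-bromopent-2-enyl]tetrahydropyran | C=CC[C@@H]1O[C@H](C/C=C(/Br)CC)[C@H](Br)C[C@H]1OCc2ccccc2 | intermediate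
22 | (2S,3R,5R,6R)-2-allyl-5-bromo-6-[(E)-3-bromopent-2-enyl]tetrahydropyran-3-ol | C=CC[C@@H]1O[C@H](C/C=C(/Br)CC)[C@H](Br)C[C@H]1O | intermediate
23 | acryloyl chloride | C=CC(=O)Cl | starting material
24 | (2S,3R,5R,6R)-2-allyl-5-bromo-6-[(E)-3-bromopent-2-enyl]tetrahydropyran-3-yl acrylate | C=CC[C@@H]1O[C@H](C/C=C(/Br)CC)[C@H](Br)C[C@H]1OC(=O)C=C | intermediate
25 | trans-fused (Z)-unsaturated seven-membered lactone (C2 carbonyl, C3=C4; 6S,7R,9R,10R) | O=C1/C=C\C[C@@H]2O[C@H](C/C=C(/Br)CC)[C@H](Br)C[C@H]2O1 | intermediate
26 | (Z)-unsaturated seven-membered lactol (C2 hemiacetal, anomeric mixture) | OC1/C=C\C[C@@H]2O[C@H](C/C=C(/Br)CC)[C@H](Br)C[C@H]2O1 | intermediate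
27 | trimethylsilyldiazomethane | C[Si](C)(C)C=[N+]=[N-] | starting material
28 | (Z)-hydroxy enal, open form of 26 (C2 aldehyde, free C7 hydroxyl) | O=C/C=C\C[C@@H]1O[C@H](C/C=C(/Br)CC)[C@H](Br)C[C@H]1O | intermediate
29 | (2S,3R,5R,6R)-5-bromo-6-[(E)-3-bromopent-2-enyl]-2-[(Z)-pent-2-en-4-ynyl]tetrahydropyran-3-ol | C#C/C=C\C[C@@H]1O[C@H](C/C=C(/Br)CC)[C@H](Br)C[C@H]1O | intermediate
30 | (2S,3S,5R,6R)-5-bromo-6-[(E)-3-bromopent-2-enyl]-3-chloro-2-[(Z)-pent-2-en-4-ynyl]tetrahydropyran | C#C/C=C\C[C@@H]1O[C@H](C/C=C(/Br)CC)[C@H](Br)C[C@@H]1Cl | target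

## Step count and risks

Total steps: 19. Longest linear sequence: 19 steps (1 → 30).

**Step 16 (key step).** The likeliest failure is intermolecular metathesis through the allyl group (dimerisation or oligomerisation) outrunning closure onto the electron-poor acrylate. Chelation of the ester carbonyl to the ruthenium alkylidene could also slow turnover. Fallback, from 22 and back to the route at 29: the C7 hydroxyl is silylated (Et3SiCl, imidazole) to the triethylsilyl ether F1. The terminal alkene is cleaved selectively (OsO4 cat., NaIO4, 2,6-lutidine; the bromoalkene is electron-poor and trisubstituted) to the aldehyde F2. Peterson olefination with lithiated 1-(tert-butyldimethylsilyl)-3-(trimethylsilyl)prop-1-yne (t-BuLi, THF, −78 °C) gives the (Z)-silyl enyne F3, and n-Bu4NF buffered with AcOH removes both silyl groups to give 29. This gives up the ring-enforced geometry for a kinetically Z-selective olefination.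

**Step 7.** Incomplete or non-regioselective hydromagnesiation, configurational drift of the α-silyl vinyl Grignard reagent before it is trapped, or sluggish alkylation of this hindered nucleophile by iodoethane would erode the geometry that the bromoalkene inherits. Fallback, from 8 and back at 11: cis hydroalumination (i-Bu2AlH, N-methylpyrrolidine, heptane) and iodinolysis give the (E)-α-iodovinylsilane F4. Negishi coupling with EtZnCl and PdCl2(dppf) then replaces iodine by ethyl with retention to give 11.

**Step 10.** Hydrolysis of the methyl glycoside may be slow because the C2 benzyloxy and C4 bromo groups destabilise the oxocarbenium ion, and prolonged hot acid could begin to hydrate the bromoalkene. Fallback, from 16 and back at 17: acetolysis (Ac2O, AcOH, cat. H2SO4, 0 °C) exchanges the anomeric methoxy group for acetate under anhydrous conditions to give the anomeric acetate F5, and hydrazine acetate in DMF removes the anomeric acetyl group selectively to give 17.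

**Step 18.** Before the diazo anion adds, the (Z)-enal can isomerise to the E-isomer, or the C7 alkoxide can add in conjugate fashion to C4 and close a tetrahydrofuran. Base-induced loss of HBr from the axial C9 bromide is a lesser risk. Fallback, from 25 and back at 29: the lactone is opened with MeNH(OMe)·HCl and AlMe3 to the (Z)-hydroxy Weinreb amide F6, which is silylated (Et3SiOTf, 2,6-lutidine) to the silyl ether F7. Reduction with i-Bu2AlH gives the O-silylated (Z)-enal F8, which has no free alkoxide and no ring-chain equilibrium. Colvin homologation gives the silyl enyne F9, and HF·pyridine gives 29.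

**Step 19.** Displacement at C7 must pass syn to the axial C9 bromide and next to the C6 chain, so substitution may stall at the alkoxyphosphonium stage or divert to elimination. Fallback, from 29 and back at 30: the alcohol is converted with ClCH2SO2Cl and 2,6-lutidine into the chloromethanesulfonate F10, a small and highly reactive leaving group, which is displaced with inversion by LiCl in DMF to give 30.

## Further compounds

F1 | step 16 | triethylsilyl ether of 22 | C=CC[C@@H]1O[C@H](C/C=C(/Br)CC)[C@H](Br)C[C@H]1O[Si](CC)(CC)CC
F2 | step 16 | C4 aldehyde from cleavage of the allyl group of F1 | O=CC[C@@H]1O[C@H](C/C=C(/Br)CC)[C@H](Br)C[C@H]1O[Si](CC)(CC)CC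
F3 | step 16 | (Z)-enyne with C1 tert-butyldimethylsilyl and C7 O-triethylsilyl groups | CC(C)(C)[Si](C)(C)C#C/C=C\C[C@@H]1O[C@H](C/C=C(/Br)CC)[C@H](Br)C[C@H]1O[Si](CC)(CC)CC
F4 | step 7 | (E)-α-iodovinylsilane (iodine and SiMe3 on C13, iodine trans to C11) | CO[C@H]1O[C@H](C/C=C(/I)[Si](C)(C)C)[C@@H](O[Si](CC)(CC)CC)C[C@H]1OCc2ccccc2
F5 | step 10 | 1-O-acetyl-2-O-benzyl-4-bromo-6-C-[(E)-2-bromobut-1-enyl]-3,4,6-trideoxy-D-xylo-hexopyranose (anomeric mixture) | CC(=O)OC1O[C@H](C/C=C(/Br)CC)[C@H](Br)C[C@H]1OCc2ccccc2
F6 | step 18 | (Z)-N-methoxy-N-methyl enamide with free C7 hydroxyl | CON(C)C(=O)/C=C\C[C@@H]1O[C@H](C/C=C(/Br)CC)[C@H](Br)C[C@H]1O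
F7 | step 18 | C7 O-triethylsilyl ether of F6 | CON(C)C(=O)/C=C\C[C@@H]1O[C@H](C/C=C(/Br)CC)[C@H](Br)C[C@H]1O[Si](CC)(CC)CC
F8 | step 18 | C7 O-triethylsilyl (Z)-enal | O=C/C=C\C[C@@H]1O[C@H](C/C=C(/Br)CC)[C@H](Br)C[C@H]1O[Si](CC)(CC)CC
F9 | step 18 | C7 O-triethylsilyl (Z)-enyne | C#C/C=C\C[C@@H]1O[C@H](C/C=C(/Br)CC)[C@H](Br)C[C@H]1O[Si](CC)(CC)CC
F10 | step 19 | C7 chloromethanesulfonate of 29 | C#C/C=C\C[C@@H]1O[C@H](C/C=C(/Br)CC)[C@H](Br)C[C@H]1OS(=O)(=O)CCl
A1 | alternative 1 | all-equatorial 4-nitrotetrahydropyran-3,5-diol | COC(OC)C[C@@H]1O[C@H](CCO[Si](c2ccccc2)(c2ccccc2)C(C)(C)C)[C@@H](O)[C@H]([N+](=O)[O-])[C@H]1O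
A2 | alternative 1 | dialdehyde ether | COC(OC)C[C@@H](C=O)O[C@H](CCO[Si](c1ccccc1)(c1ccccc1)C(C)(C)C)C=O
A3 | alternative 1 | nitromethane | C[N+](=O)[O-]
A4 | alternative 2 | meso-8-oxabicyclo[3.2.1]oct-6-en-3-one | O=C1C[C@H]2C=C[C@@H](C1)O2
A5 | alternative 2 | furan | c1ccoc1
A6 | alternative 2 | 1,1,3,3-tetrabromoacetone | O=C(C(Br)Br)C(Br)Br
A7 | alternative 3 | cis-2-allyl-6-alkyl-5-silyloxytetrahydropyran-3-one | COc1ccc(COCC[C@@H]2O[C@H](CC=C)C(=O)C[C@H]2O[Si](C)(C)C(C)(C)C)cc1
A8 | alternative 3 | allyl ether diazoketone | COc1ccc(COCC[C@H](OCC=C)[C@H](O[Si](C)(C)C(C)(C)C)CC(=O)C=[N+]=[N-])cc1
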